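**Assumptions (one line each)**
- The target has no stereocentres, so "single enantiomer" is moot. Both C=C bonds are E, and the 24-membered ring is the zwitterion (aryl sulfate / protonated N4).
- 3,4-Disubstituted ring A carries the sulfate para to its vinyl group. Ring B is the para-substituted aryl ether. The propyl-N amide belongs to the ring-B cinnamoyl unit, and the butyl-N amide to the ring-A unit.

**Retrosynthesis**
- The sulfate is installed last (SO3·py on the free phenol) after removing the N4 carbamate.
- The 24-membered ring is closed in the penultimate step. An aryl radical from ring A (Ar–I) adds to a terminal acrylamide on the butyl-N arm. The radical is then oxidised and loses HI, which sets the E-cinnamamide (Pd/visible-light radical Heck-type macrocyclisation).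
- The cyclisation precursor comes from reductive amination of an N1-cinnamoyl-1,3-diaminopropane with 4-acrylamidobutanal, with in-situ N4-Boc protection.
- The diaryl ether acid is made from catechol and 1-bromo-4-iodobenzene by Ullmann coupling, Heck reaction and para-iodination. Ring A's iodide is installed last so that it is the only Ar–I.

**Route**

**Step 1**
Reactants: 1 catechol (Oc1ccccc1O); 2 1-bromo-4-iodobenzene (Brc1ccc(I)cc1)
Product: 3 2-(4-bromophenoxy)phenol
Conditions: CuI (10 mol%), N,N-dimethylglycine (30 mol%), Cs2CO3, dioxane, 100 °C; catechol 3 equiv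
Reagents that add atoms: none
Why: Ullmann-type Cu-catalysed C–O coupling occurs chemoselectively at C–I and leaves C–Br; excess catechol limits double arylation.

**Step 2**
Reactants: 3; 4 acrylic acid (C=CC(=O)O)
Product: 5 (E)-3-[4-(2-hydroxyphenoxy)phenyl]acrylic acid
Conditions: Pd(OAc)2 (5 mol%), P(o-tol)3, Et3N, DMF, 100 °C
Reagents that add atoms: none
Why: Mizoroki–Heck coupling of the aryl bromide gives the E-cinnamic acid, and the free phenol is tolerated.

**Step 3**
Reactants: 5
Product: 6 (E)-3-[4-(2-hydroxy-5-iodophenoxy)phenyl]acrylic acid
Conditions: NIS (1.05 equiv), MeCN, 0 °C → rt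
Reagents that add atoms: N-iodosuccinimide, O=C1CCC(=O)N1I (adds I)
Why: Electrophilic aromatic iodination goes para to the strongly activating OH, which puts the iodine at the position that becomes ring A's vinyl carbon; the deactivated cinnamate ring is untouched.

**Step 4**
Reactants: 7 4-aminobutan-1-ol (NCCCCO); 8 acryloyl chloride (C=CC(=O)Cl)
Product: 9 N-(4-hydroxybutyl)acrylamide
Conditions: K2CO3, THF/H2O, 0 °C
Reagents that add atoms: none
Why: Schotten–Baumann acylation is selective for N over O.

**Step 5**
Reactants: 9
Product: 10 N-(4-oxobutyl)acrylamide (4-acrylamidobutanal, C=CC(=O)NCCCC=O)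
Conditions: Dess–Martin periodinane, NaHCO3, CH2Cl2, 0 °C → rt; use crude at once
Reagents that add atoms: none
Why: Mild oxidation of the primary alcohol leaves the acrylamide intact.

**Step 6**
Reactants: 6; 11 propane-1,3-diamine (NCCCN, 6 equiv)
Product: 12 (E)-N-(3-aminopropyl)-3-[4-(2-hydroxy-5-iodophenoxy)phenyl]acrylamide
Conditions: EDC·HCl, HOBt, DMF, 0 °C → rt
Reagents that add atoms: none
Why: Carbodiimide amide coupling; the large excess of diamine gives mono-acylation, and the aryl iodide and phenol survive.

**Step 7**
Reactants: 12; 10
Product: 13 tert-butyl N-(4-acrylamidobutyl)-N-{3-[(E)-3-(4-(2-hydroxy-5-iodophenoxy)phenyl)acrylamido]propyl}carbamate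
Conditions: NaBH(OAc)3, Boc2O, Et3N, DCE, rt
Reagents that add atoms: di-tert-butyl dicarbonate, CC(C)(C)OC(=O)OC(=O)OC(C)(C)C (adds Boc)
Why: Tandem reductive amination with in-situ Boc capture forms the N4 centre without over-alkylation and masks the secondary amine against aza-Michael addition, Pd binding and sulfamation; the acrylamide, cinnamamide and ArI are inert to the hydride.

**Step 8**
Reactants: 13
Product: 14 N4-Boc macrocycle
Conditions: Pd(OAc)2 (10 mol%), Xantphos (20 mol%), Cs2CO3, PhCF3/MeCN 4:1, ~2 mM (syringe-pump addition), blue LEDs, 45 °C
Reagents that add atoms: none (HI is lost)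
Why: Proposed new method: photoexcited Pd(0)–Xantphos transfers an electron to Ar–I, giving an aryl radical/Pd(I) pair. The aryl radical adds to the terminal CH2 of the acrylamide (the only good radical acceptor in reach) to form the 24-membered ring and an α-amido radical. Pd(I) recombination, β-H elimination and base-mediated loss of HI give the thermodynamically favoured E-cinnamamide. The closest known chemistry is visible-light Pd radical Heck cyclisation and macrocyclic Heck reactions; the set stereochemistry is the new C=C (E).

**Step 9**
Reactants: 14
Product: 15 macrocyclic secondary ammonium trifluoroacetate (free phenol)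
Conditions: TFA/CH2Cl2 1:4, anisole, 0 °C → rt, 1 h; evaporate
Reagents that add atoms: trifluoroacetic acid, OC(=O)C(F)(F)F (counter-ion)
Why: Acidolysis of the Boc carbamate; the cinnamamides, phenol and diaryl ether are stable.

**Step 10**
Reactants: 15
Product: 16 target
Conditions: SO3·pyridine (4 equiv), pyridine, rt, 12 h; brief pH 3 aqueous treatment; RP-HPLC
Reagents that add atoms: sulfur trioxide–pyridine, O=S(=O)=O.c1ccncc1 (adds SO3)
Why: O-Sulfation of the phenol by a pyridine–SO3 complex; N4 stays protonated in pyridine, and any N-sulfamate is hydrolysed by the brief mild acid wash while the aryl sulfate survives.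

**Consistency check**
- Ring: the C1(=O) carbonyl joins the butyl-N, and the ring-B amide joins the propyl-N (N–CCC–N–CCCC–N), which matches the target. The ring is 24-membered.
- The ring-A iodine sits para to the phenol oxygen and meta to the ether oxygen, matching the target.
- Both alkenes are E.
- Every atom balances from 1 and 2 through 16.
- Boc is removed before sulfation, so the acid-labile aryl sulfate never meets TFA.
- All starting materials have 8 or fewer heavy atoms.

**Compound list**
1 | catechol | Oc1ccccc1O | starting material
2 | 1-bromo-4-iodobenzene | Brc1ccc(I)cc1 | starting material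
3 | 2-(4-bromophenoxy)phenol | Oc1ccccc1Oc1ccc(Br)cc1 | intermediate
4 | acrylic acid | C=CC(=O)O | starting material
5 | (E)-3-[4-(2-hydroxyphenoxy)phenyl]acrylic acid | OC(=O)/C=C/c1ccc(Oc2ccccc2O)cc1 | intermediate
6 | (E)-3-[4-(2-hydroxy-5-iodophenoxy)phenyl]acrylic acid | OC(=O)/C=C/c1ccc(Oc2cc(I)ccc2O)cc1 | intermediate
7 | 4-aminobutan-1-ol | NCCCCO | starting material
8 | acryloyl chloride | C=CC(=O)Cl | starting material
9 | N-(4-hydroxybutyl)acrylamide | C=CC(=O)NCCCCO | intermediate
10 | 4-acrylamidobutanal | C=CC(=O)NCCCC=O | intermediate
11 | propane-1,3-diamine | NCCCN | starting material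
12 | N-(3-aminopropyl) cinnamamide of acid 6 | NCCCNC(=O)/C=C/c1ccc(Oc2cc(I)ccc2O)cc1 | intermediate
13 | N4-Boc cyclisation precursor | C=CC(=O)NCCCCN(C(=O)OC(C)(C)C)CCCNC(=O)/C=C/c1ccc(Oc2cc(I)ccc2O)cc1 | intermediate
14 | N4-Boc macrocyclic phenol | O=C1/C=C/c2ccc(O)c(c2)Oc2ccc(cc2)/C=C/C(=O)NCCCN(C(=O)OC(C)(C)C)CCCCN1 | intermediate
15 | macrocyclic phenol, ammonium trifluoroacetate | O=C1/C=C/c2ccc(O)c(c2)Oc2ccc(cc2)/C=C/C(=O)NCCC[NH2+]CCCCN1.[O-]C(=O)C(F)(F)F | intermediate
16 | target | O=C1/C=C/c2ccc(OS(=O)(=O)O)c(c2)Oc2ccc(cc2)/C=C/C(=O)NCCCNCCCCN1 | target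

**Totals:** 10 steps in total; longest linear sequence 8 steps (1 → 2 → 3 → 6 → 7 → 8 → 9 → 10).

**Three steps most likely to fail**
1. **Step 8, radical macrocyclisation.** The aryl radical may abstract H from the solvent (giving Ar–H) or the reaction may oligomerise. Fallback: swap the acrylamide for a β-(phenylsulfonyl)acrylamide and generate the aryl radical with (TMS)3SiH/initiator, so that radical addition–β-fragmentation gives the E-alkene without a metal or oxidant.
2. **Step 7, reductive amination with the aldehyde.** The aldehyde may cyclise to the N-acyl hemiaminal, or the primary amine may add to the acrylamide. Fallback: build the polyamine core first (putrescine + acrylonitrile, N8-Boc, Raney Ni/H2 to give N8-Boc-spermidine), then acylate N1 and N8 stepwise with the acids.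
3. **Step 10, late sulfation.** This may give poor O- versus N-selectivity or lose the sulfate during work-up. Fallback: sulfate acid 6 early (SO3·NMe3, aqueous NaOH) and carry the aryl sulfate as its Bu4N salt. Switch the N4 group from Boc to a base-labile trifluoroacetamide, removed at the end with K2CO3/MeOH.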